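**Retrosynthetic overview** (chromene numbering O1, C2, C3, C4, C4a, C5–C8, C8a is used for the ring B part)
1. Target 21 ← chromanol 20: one acid treatment dehydrates C4–OH to the C3=C4 alkene and removes two MOM ethers and the dioxolane.
2. Pyran ring (the only ring built; rings A and B are bought as benzenes) ← fluoro keto-aldehyde 18 + the three-atom unit LiCH2–C(CH3)2–OLi: C3–C4 by carbonyl addition, then O1–C8a by SNAr, in one flask.
3. Enabling feature: the benzophenone C=O sits on C8 of ring B, ortho to C8a, so a fluorine on C8a is displaceable. The formyl carbon C4 sits on C4a, the other ortho neighbour of C8a, so the alkoxide three atoms away closes a six-membered ring. C2 is quaternary and C4a bears no hydrogen, so loss of water can only give C3=C4.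
4. Benzophenone C–C bond ← ring B aryllithium (C8, between F and OMOM, aldehyde masked in the flask) + ring A aldehyde 11, then oxidation.
5. Ring A aldehyde 11 ← 2-hydroxy-3-methylbenzaldehyde 1 (Elbs oxidation, protection, ortho-lithiation/formylation, prenylation); ring B aldehyde 13 ← 2-fluoro-4-hydroxybenzaldehyde 12.

Key step: step 10

Remark: the target is made as the open hydroxy-aldehyde shown by its SMILES (a possible equilibrium with the seven-membered lactol from the ring B phenol and the formyl group is a property of the compound itself); it has no stereocentre, so 17 and 20 are carried as racemates.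

**Step 1**
Reactants: 1 2-hydroxy-3-methylbenzaldehyde
Product: 3 2,5-dihydroxy-3-methylbenzaldehyde, via aryl sulfate 2 (not isolated)
Conditions: K2S2O8, aq NaOH, 0 → 20 °C; then aq HCl, 70 °C
Reagents that add atoms: potassium peroxodisulfate K2S2O8, [K+].[K+].[O-]S(=O)(=O)OOS(=O)(=O)[O-]
Why: Elbs persulfate oxidation: the phenoxide of 1 should attack the peroxide oxygen through its free para carbon, and acid hydrolysis of aryl sulfate 2 should give the hydroquinone.

**Step 2**
Reactants: 3 2,5-dihydroxy-3-methylbenzaldehyde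
Product: 4 2-hydroxy-5-(methoxymethoxy)-3-methylbenzaldehyde
Conditions: MOMCl (1.05 equiv), i-Pr2NEt, CH2Cl2, 0 °C
Reagents that add atoms: chloromethyl methyl ether (MOMCl), COCCl
Why: Williamson-type O-alkylation; the 2-OH is held in a hydrogen bond to the aldehyde and flanked by the methyl group, so one equivalent of MOMCl should go to the free 5-OH.

**Step 3**
Reactants: 4 2-hydroxy-5-(methoxymethoxy)-3-methylbenzaldehyde
Product: 5 2-[(tert-butyldimethylsilyl)oxy]-5-(methoxymethoxy)-3-methylbenzaldehyde
Conditions: TBSCl, imidazole, DMF, rt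
Reagents that add atoms: tert-butyldimethylsilyl chloride (TBSCl), CC(C)(C)[Si](C)(C)Cl
Why: Phenol silylation gives a cap that survives butyllithium (a prenyl ether would not) and can later be removed by fluoride beside the MOM ether.

**Step 4**
Reactants: 5 2-[(tert-butyldimethylsilyl)oxy]-5-(methoxymethoxy)-3-methylbenzaldehyde
Product: 6 2-{2-[(tert-butyldimethylsilyl)oxy]-5-(methoxymethoxy)-3-methylphenyl}-1,3-dioxolane
Conditions: TMSOCH2CH2OTMS, TMSOTf (cat.), CH2Cl2, −78 °C; pyridine quench
Reagents that add atoms: 1,2-bis(trimethylsilyloxy)ethane, C[Si](C)(C)OCCO[Si](C)(C)C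
Why: Aprotic acetalisation with a bis-silyl glycol and catalytic silyl triflate at low temperature should spare the MOM and TBS ethers and gives a dioxolane that both masks the aldehyde and directs the next metalation.

**Step 5**
Reactants: 6 2-{2-[(tert-butyldimethylsilyl)oxy]-5-(methoxymethoxy)-3-methylphenyl}-1,3-dioxolane
Product: 9 3-[(tert-butyldimethylsilyl)oxy]-2-(1,3-dioxolan-2-yl)-6-(methoxymethoxy)-4-methylbenzaldehyde, via aryllithium 7 (not isolated), via lithium hemiaminal alkoxide 8 (not isolated)
Conditions: n-BuLi, TMEDA, THF, −78 → −20 °C; DMF, −78 °C → rt; H2O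
Reagents that add atoms: N,N-dimethylformamide, CN(C)C=O
Why: Directed ortho-metalation: the only ring hydrogen flanked by two directing groups (dioxolane and OMOM) should be removed, and formylation of aryllithium 7 with DMF places the future ketone carbon.

**Step 6**
Reactants: 9 3-[(tert-butyldimethylsilyl)oxy]-2-(1,3-dioxolan-2-yl)-6-(methoxymethoxy)-4-methylbenzaldehyde
Product: 11 2-(1,3-dioxolan-2-yl)-6-(methoxymethoxy)-4-methyl-3-[(3-methylbut-2-en-1-yl)oxy]benzaldehyde, via cesium phenoxide 10 (not isolated)
Conditions: CsF, prenyl bromide, DMF, rt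
Reagents that add atoms: 1-bromo-3-methylbut-2-ene (prenyl bromide), CC(C)=CCBr
Why: One-pot fluoride desilylation and Williamson etherification: CsF should free phenoxide 10, which is alkylated by SN2 at the primary allylic carbon.

**Step 7**
Reactants: 12 2-fluoro-4-hydroxybenzaldehyde
Product: 13 2-fluoro-4-(methoxymethoxy)benzaldehyde
Conditions: MOMCl, i-Pr2NEt, CH2Cl2, 0 °C → rt
Reagents that add atoms: chloromethyl methyl ether (MOMCl), COCCl
Why: Williamson-type MOM protection of the acidic para-formyl phenol; the MOM ether later acidifies the neighbouring ring hydrogen.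

**Step 8**
Reactants: 13 2-fluoro-4-(methoxymethoxy)benzaldehyde; 11 2-(1,3-dioxolan-2-yl)-6-(methoxymethoxy)-4-methyl-3-[(3-methylbut-2-en-1-yl)oxy]benzaldehyde
Product: 17 3-{[2-(1,3-dioxolan-2-yl)-6-(methoxymethoxy)-4-methyl-3-[(3-methylbut-2-en-1-yl)oxy]phenyl](hydroxy)methyl}-2-fluoro-4-(methoxymethoxy)benzaldehyde (racemic), via amino alkoxide 14 (not isolated), via aryllithium 15 (not isolated), via dilithium adduct 16 (not isolated)
Conditions: N-methylpiperazine, n-BuLi, THF, −20 °C; 13; n-BuLi, −78 °C; 11, −78 → −40 °C; H2O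
Reagents that add atoms: none
Why: In situ α-amino alkoxide protection followed by directed ortho-metalation: the lithium amide masks the aldehyde of 13 as 14, n-BuLi should then remove the most acidic ring hydrogen (between F and OMOM), and aryllithium 15 adds 1,2 to the aldehyde of 11, the aqueous quench returning the ring B aldehyde (the carbinol centre forms as a racemate and is oxidised away in step 9).

**Step 9**
Reactants: 17 the diarylmethanol from step 8
Product: 18 3-{2-(1,3-dioxolan-2-yl)-6-(methoxymethoxy)-4-methyl-3-[(3-methylbut-2-en-1-yl)oxy]benzoyl}-2-fluoro-4-(methoxymethoxy)benzaldehyde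
Conditions: Dess–Martin periodinane, pyridine, CH2Cl2, 0 °C → rt
Reagents that add atoms: none
Why: Dess–Martin oxidation of the hindered diarylmethanol to the benzophenone; the aldehyde, acetal, MOM ethers and prenyl ether should be inert to the buffered reagent.

**Step 10**
Reactants: 18 the fluoro keto-aldehyde from step 9
Product: 20 {2-(1,3-dioxolan-2-yl)-6-(methoxymethoxy)-4-methyl-3-[(3-methylbut-2-en-1-yl)oxy]phenyl}[4-hydroxy-7-(methoxymethoxy)-2,2-dimethyl-3,4-dihydro-2H-chromen-8-yl]methanone (racemic), via dilithium diolate 19 (not isolated)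
Conditions: ClCH2C(CH3)2OH (1.3 equiv), n-BuLi (1.3 equiv), THF, −78 °C; LiC10H8 (lithium naphthalenide, 2.5 equiv), −78 °C; 18, −78 °C; DMPU, −78 → 45 °C; H2O
Reagents that add atoms: 1-chloro-2-methylpropan-2-ol, CC(C)(O)CCl
Why: Proposed new method: the alkyllithium carbon of LiCH2C(CH3)2OLi (made at −78 °C from the chlorohydrin by O-deprotonation and reductive C–Cl lithiation) should add to the ring B aldehyde to form C3–C4 and give dilithium diolate 19, and on warming with DMPU the tertiary alkoxide of 19 should attack C8a and expel fluoride through a Meisenheimer adduct stabilised by the ortho benzophenone carbonyl, forming O1–C8a. The closest known reaction types are the 1,2-addition of β-oxido alkyllithiums to aldehydes (giving 1,3-diols) and the intramolecular SNAr of alkoxides onto ortho-fluoroaryl ketones (giving chromans); joining them in one flask as a three-atom-plus-three-atom annulation is the untested part. The pyran ring closes by a six-membered intramolecular addition–elimination at the sp2 carbon C8a with the leaving fluoride outside the new ring (exo-type closure); the secondary C4 alkoxide cannot compete because it would have to form a four-membered ring. The C4 carbinol centre arises without control (racemate), which is harmless because step 11 removes it. The step needs the alkyllithium to choose the aldehyde over the ketone and over the C–F carbon: the ketone is shielded by four ortho substituents, the addition is run at −78 °C with a small excess of reagent, and LiC10H8 is kept in deficit so that no radical anion is left to reduce the benzophenone.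

**Step 11**
Reactants: 20 the chromanol from step 10
Product: 21 3-hydroxy-2-(7-hydroxy-2,2-dimethyl-2H-chromene-8-carbonyl)-5-methyl-6-[(3-methylbut-2-en-1-yl)oxy]benzaldehyde
Conditions: 2 M aq HCl, THF, 40 °C
Reagents that add atoms: water, O
Why: Acid-catalysed E1 dehydration and acetal hydrolysis in one treatment: the C4 cation is stabilised by O1 and by the C7 oxygen and can lose a proton only from C3 (giving the C3=C4 alkene), while both MOM ethers, activated by the ortho carbonyl, and the dioxolane should hydrolyse under the same mild conditions.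

**Compound list**
1 | 2-hydroxy-3-methylbenzaldehyde | Cc1cccc(C=O)c1O | starting material
2 | potassium 3-formyl-4-hydroxy-5-methylphenyl sulfate (formed in the flask) | Cc1cc(OS(=O)(=O)[O-])cc(C=O)c1O.[K+] | intermediate
3 | 2,5-dihydroxy-3-methylbenzaldehyde | Cc1cc(O)cc(C=O)c1O | intermediate
4 | 2-hydroxy-5-(methoxymethoxy)-3-methylbenzaldehyde | COCOc1cc(C)c(O)c(C=O)c1 | intermediate
5 | 2-[(tert-butyldimethylsilyl)oxy]-5-(methoxymethoxy)-3-methylbenzaldehyde | COCOc1cc(C)c(O[Si](C)(C)C(C)(C)C)c(C=O)c1 | intermediate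
6 | 2-{2-[(tert-butyldimethylsilyl)oxy]-5-(methoxymethoxy)-3-methylphenyl}-1,3-dioxolane | COCOc1cc(C)c(O[Si](C)(C)C(C)(C)C)c(C2OCCO2)c1 | intermediate
7 | {3-[(tert-butyldimethylsilyl)oxy]-2-(1,3-dioxolan-2-yl)-6-(methoxymethoxy)-4-methylphenyl}lithium (formed in the flask) | COCOc1cc(C)c(O[Si](C)(C)C(C)(C)C)c(C2OCCO2)c1[Li] | intermediate
8 | lithium (dimethylamino){3-[(tert-butyldimethylsilyl)oxy]-2-(1,3-dioxolan-2-yl)-6-(methoxymethoxy)-4-methylphenyl}methanolate (racemic, formed in the flask) | COCOc1cc(C)c(O[Si](C)(C)C(C)(C)C)c(C2OCCO2)c1C(O[Li])N(C)C | intermediate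
9 | 3-[(tert-butyldimethylsilyl)oxy]-2-(1,3-dioxolan-2-yl)-6-(methoxymethoxy)-4-methylbenzaldehyde | COCOc1cc(C)c(O[Si](C)(C)C(C)(C)C)c(C2OCCO2)c1C=O | intermediate
10 | cesium 2-(1,3-dioxolan-2-yl)-3-formyl-4-(methoxymethoxy)-6-methylphenolate (formed in the flask) | COCOc1cc(C)c([O-])c(C2OCCO2)c1C=O.[Cs+] | intermediate
11 | 2-(1,3-dioxolan-2-yl)-6-(methoxymethoxy)-4-methyl-3-[(3-methylbut-2-en-1-yl)oxy]benzaldehyde | COCOc1cc(C)c(OCC=C(C)C)c(C2OCCO2)c1C=O | intermediate
12 | 2-fluoro-4-hydroxybenzaldehyde | O=Cc1ccc(O)cc1F | starting material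
13 | 2-fluoro-4-(methoxymethoxy)benzaldehyde | COCOc1ccc(C=O)c(F)c1 | intermediate
14 | lithium [2-fluoro-4-(methoxymethoxy)phenyl](4-methylpiperazin-1-yl)methanolate (racemic, formed in the flask) | COCOc1ccc(C(O[Li])N2CCN(C)CC2)c(F)c1 | intermediate
15 | lithium [2-fluoro-3-lithio-4-(methoxymethoxy)phenyl](4-methylpiperazin-1-yl)methanolate (racemic, formed in the flask) | COCOc1ccc(C(O[Li])N2CCN(C)CC2)c(F)c1[Li] | intermediate
16 | dilithium dialkoxide from addition of 15 to 11 (mixture of diastereomers, formed in the flask) | COCOc1ccc(C(O[Li])N2CCN(C)CC2)c(F)c1C(O[Li])c1c(OCOC)cc(C)c(OCC=C(C)C)c1C1OCCO1 | intermediate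
17 | 3-{[2-(1,3-dioxolan-2-yl)-6-(methoxymethoxy)-4-methyl-3-[(3-methylbut-2-en-1-yl)oxy]phenyl](hydroxy)methyl}-2-fluoro-4-(methoxymethoxy)benzaldehyde (racemic) | COCOc1ccc(C=O)c(F)c1C(O)c1c(OCOC)cc(C)c(OCC=C(C)C)c1C1OCCO1 | intermediate
18 | 3-{2-(1,3-dioxolan-2-yl)-6-(methoxymethoxy)-4-methyl-3-[(3-methylbut-2-en-1-yl)oxy]benzoyl}-2-fluoro-4-(methoxymethoxy)benzaldehyde | COCOc1ccc(C=O)c(F)c1C(=O)c1c(OCOC)cc(C)c(OCC=C(C)C)c1C1OCCO1 | intermediate
19 | dilithium 1,3-diolate from addition of LiCH2C(CH3)2OLi to the aldehyde of 18 (racemic, formed in the flask) | COCOc1ccc(C(O[Li])CC(C)(C)O[Li])c(F)c1C(=O)c1c(OCOC)cc(C)c(OCC=C(C)C)c1C1OCCO1 | intermediate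
20 | {2-(1,3-dioxolan-2-yl)-6-(methoxymethoxy)-4-methyl-3-[(3-methylbut-2-en-1-yl)oxy]phenyl}[4-hydroxy-7-(methoxymethoxy)-2,2-dimethyl-3,4-dihydro-2H-chromen-8-yl]methanone (racemic) | COCOc1ccc2C(O)CC(C)(C)Oc2c1C(=O)c1c(OCOC)cc(C)c(OCC=C(C)C)c1C1OCCO1 | intermediate
21 | 3-hydroxy-2-(7-hydroxy-2,2-dimethyl-2H-chromene-8-carbonyl)-5-methyl-6-[(3-methylbut-2-en-1-yl)oxy]benzaldehyde (CNP0150093.0) | CC(C)=CCOc1c(C)cc(O)c(C(=O)c2c(O)ccc3C=CC(C)(C)Oc23)c1C=O | target

**Step count**
Total steps: 11. Longest linear sequence: 10 steps (steps 1–6 and 8–11); step 7 is the one-step side branch.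

**Steps most likely to fail**

1. Step 10 (proposed method). What may go wrong: reduction of the benzophenone by leftover radical anion, addition of the alkyllithium to the ketone or the C–F carbon, or a stalled ring closure of the lithium alkoxide. Fallback with known reactions only, setting out from 18 and coming back at 20: the lithium enolate of tert-butyl acetate (LiN(i-Pr)2, THF, −78 °C) should add to the aldehyde alone (ester enolate aldol addition) to give the β-hydroxy ester F1. Excess MeMgBr (THF, 0 °C) should turn the ester into the tertiary carbinol, the 1,3-diol F2, the shielded ketone being left alone. KOtBu in THF/DMF should then close the pyran ring by intramolecular SNAr and give 20.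

2. Step 8. What may go wrong: loss of LiF from the ortho-fluoro aryllithium (aryne formation), metalation next to the amino alkoxide instead of between F and OMOM, or slow addition to the doubly ortho-substituted aldehyde. Fallback, setting out from 13 and coming back at 18: the aldehyde is masked as an isolable acyclic acetal instead of in the flask. MeOSiMe3 with catalytic TMSOTf (CH2Cl2, −78 °C) should give the dimethyl acetal F3. n-BuLi (THF, −78 °C) should lithiate between F and OMOM to the aryllithium F4, which adds to 11 to give the carbinol F5. Dess–Martin oxidation should give the ketone F6. The acyclic, electron-rich dimethyl acetal should then hydrolyse well before the hindered dioxolane (catalytic PPTS, wet acetone, 0 °C), which gives 18.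

3. Step 11. What may go wrong: acid cleavage of the prenyl ether, or capture of released formaldehyde by the electron-rich rings, while the MOM ethers are coming off. Fallback, setting out from 20 and coming back at 21: the events are separated and the Brønsted acid is avoided. MsCl and Et3N (CH2Cl2, 0 °C) should convert the benzylic alcohol into the mesylate F7, which should eliminate in the flask to the protected chromene F8. TMSOTf with 2,2'-bipyridyl (CH2Cl2, 0 °C), followed by water, should then cleave both aryl MOM ethers and the dioxolane through pyridinium intermediates under buffered, aprotic conditions and give 21.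

**Further compounds**
F1 | step 10 | tert-butyl 3-{3-[2-(1,3-dioxolan-2-yl)-6-(methoxymethoxy)-4-methyl-3-[(3-methylbut-2-en-1-yl)oxy]benzoyl]-2-fluoro-4-(methoxymethoxy)phenyl}-3-hydroxypropanoate (racemic) | COCOc1ccc(C(O)CC(=O)OC(C)(C)C)c(F)c1C(=O)c1c(OCOC)cc(C)c(OCC=C(C)C)c1C1OCCO1
F2 | step 10 | 1-{3-[2-(1,3-dioxolan-2-yl)-6-(methoxymethoxy)-4-methyl-3-[(3-methylbut-2-en-1-yl)oxy]benzoyl]-2-fluoro-4-(methoxymethoxy)phenyl}-3-methylbutane-1,3-diol (racemic) | COCOc1ccc(C(O)CC(C)(C)O)c(F)c1C(=O)c1c(OCOC)cc(C)c(OCC=C(C)C)c1C1OCCO1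
F3 | step 8 | 1-(dimethoxymethyl)-2-fluoro-4-(methoxymethoxy)benzene | COCOc1ccc(C(OC)OC)c(F)c1
F4 | step 8 | [3-(dimethoxymethyl)-2-fluoro-6-(methoxymethoxy)phenyl]lithium (formed in the flask) | COCOc1ccc(C(OC)OC)c(F)c1[Li]
F5 | step 8 | [3-(dimethoxymethyl)-2-fluoro-6-(methoxymethoxy)phenyl]{2-(1,3-dioxolan-2-yl)-6-(methoxymethoxy)-4-methyl-3-[(3-methylbut-2-en-1-yl)oxy]phenyl}methanol (racemic) | COCOc1ccc(C(OC)OC)c(F)c1C(O)c1c(OCOC)cc(C)c(OCC=C(C)C)c1C1OCCO1
F6 | step 8 | [3-(dimethoxymethyl)-2-fluoro-6-(methoxymethoxy)phenyl]{2-(1,3-dioxolan-2-yl)-6-(methoxymethoxy)-4-methyl-3-[(3-methylbut-2-en-1-yl)oxy]phenyl}methanone | COCOc1ccc(C(OC)OC)c(F)c1C(=O)c1c(OCOC)cc(C)c(OCC=C(C)C)c1C1OCCO1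
F7 | step 11 | 8-{2-(1,3-dioxolan-2-yl)-6-(methoxymethoxy)-4-methyl-3-[(3-methylbut-2-en-1-yl)oxy]benzoyl}-7-(methoxymethoxy)-2,2-dimethyl-3,4-dihydro-2H-chromen-4-yl methanesulfonate (racemic, formed in the flask) | COCOc1ccc2C(OS(C)(=O)=O)CC(C)(C)Oc2c1C(=O)c1c(OCOC)cc(C)c(OCC=C(C)C)c1C1OCCO1
F8 | step 11 | {2-(1,3-dioxolan-2-yl)-6-(methoxymethoxy)-4-methyl-3-[(3-methylbut-2-en-1-yl)oxy]phenyl}[7-(methoxymethoxy)-2,2-dimethyl-2H-chromen-8-yl]methanone | COCOc1ccc2C=CC(C)(C)Oc2c1C(=O)c1c(OCOC)cc(C)c(OCC=C(C)C)c1C1OCCO1
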